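The route rests on disconnecting ring B at the bond between the ring-fusion CH and the ring B methylene (the carbon that first carries an ester). The quaternary carbon shared by ring A (diacetoxycyclohexane), ring B (cyclopentanone) and ring C (azonane) lies para to the methyl-bearing, oxygenated carbon of ring A, so ring A is a hidden 4,4-disubstituted cyclohexa-2,5-dienone with two enantiotopic enone arms. A chiral amine–thiourea makes the tethered β-keto ester add to one arm: one operation closes ring B and sets the quaternary carbon and the fusion CH. The precursor is an achiral dienone carrying a 3-silyloxypropyl chain and a 3-oxobutanoate chain on C-4.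

Key step: step 7

Assumption: the sense of induction in step 7 cannot be assigned beforehand; the quinine-derived catalyst is written, and its quinidine-derived pseudoenantiomer is used if the first run gives the antipode of 13.

Design notes:
- **Side chain.** The C-4 side chain of the dienone is carried as a silyl-protected 3-hydroxypropyl group and not as an alkene. No hydroboration is then needed next to ketones, and no second alkene competes in the oxidations.
- **Ester.** The methyl ester is exchanged for an allyl ester in step 10, so that the carboxyl group later leaves at room temperature under zerovalent palladium.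
- **Secondary carbinol of ring A.** Its oxygen must sit on the ring B face, which nucleophiles avoid. A direct nucleophilic epoxidation of the enone in 13 would be expected to attack trans to the ring B carbon on the fusion CH and give the wrong epimer. The oxygen is therefore first placed on that carbon as a ketone (steps 8 and 9), and hydride is then delivered from the open face (step 11).
- **Locants.** Bicyclic intermediates use hexahydroindene numbering: C-1 ester carbon, C-2 ring B ketone, C-3 ring B methylene next to the quaternary C-3a, C-4 to C-7 ring A, C-7a fusion CH.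

Step 1
Reactants: 1 pentane-1,5-diol
Product: 2 5-[(tert-butyldiphenylsilyl)oxy]pentan-1-ol
Conditions: NaH (1.0 equiv), THF, 0 °C to rt; tBuPh2SiCl (1.0 equiv), rt
Reagents that add atoms: tert-butyl(chloro)diphenylsilane, CC(C)(C)[Si](Cl)(c1ccccc1)c1ccccc1
Why: Williamson-type O-silylation of the monosodium alkoxide of a symmetric diol should give the monoether selectively; this bulky silyl group is chosen because it must later outlast aqueous acid, hydrides and lithium amide.

Step 2
Reactants: 2 5-[(tert-butyldiphenylsilyl)oxy]pentan-1-ol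
Product: 3 5-[(tert-butyldiphenylsilyl)oxy]pentanal
Conditions: TEMPO (10 mol%), PhI(OAc)2 (1.1 equiv), CH2Cl2, rt
Reagents that add atoms: none
Why: TEMPO-catalysed (oxoammonium) oxidation stops at the aldehyde and leaves the silyl ether untouched.

Step 3
Reactants: 3 5-[(tert-butyldiphenylsilyl)oxy]pentanal; 4 methyl (E)-4-bromo-3-methoxybut-2-enoate
Product: 7 methyl (E)-8-[(tert-butyldiphenylsilyl)oxy]-5-formyl-3-methoxyoct-2-enoate (racemic), via N-cyclohexyl aldimine 5 (not isolated), via C-alkylated aldimine 6 (not isolated)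
Conditions: cyclohexylamine, 4 Å MS, Et2O, rt; LiN(iPr)2 (1.05 equiv), THF, 0 °C; 4, −78 °C to rt; aq. oxalic acid, rt
Reagents that add atoms: none
Why: Stork metalloenamine alkylation: the lithiated aldimine is C-alkylated once by the SN2-reactive allylic bromide and mild acid then frees the aldehyde without hydrolysing the β-methoxy enoate; the new stereocentre is racemic and is erased in step 5.

Step 4
Reactants: 7 methyl (E)-8-[(tert-butyldiphenylsilyl)oxy]-5-formyl-3-methoxyoct-2-enoate; 8 methyl vinyl ketone
Product: 10 methyl (E)-4-(1-{3-[(tert-butyldiphenylsilyl)oxy]propyl}-4-oxocyclohex-2-en-1-yl)-3-methoxybut-2-enoate (racemic), via keto aldehyde Michael adduct 9 (not isolated)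
Conditions: KOH (0.2 equiv), MeOH, 0 °C to 50 °C
Reagents that add atoms: none
Why: Robinson annulation: base-catalysed Michael addition of the α-branched aldehyde to the enone creates the quaternary carbon, and aldol condensation of the methyl ketone onto the now non-enolisable aldehyde closes the cyclohexenone.

Step 5
Reactants: 10 methyl (E)-4-(1-{3-[(tert-butyldiphenylsilyl)oxy]propyl}-4-oxocyclohex-2-en-1-yl)-3-methoxybut-2-enoate
Product: 11 methyl (E)-4-(1-{3-[(tert-butyldiphenylsilyl)oxy]propyl}-4-oxocyclohexa-2,5-dien-1-yl)-3-methoxybut-2-enoate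
Conditions: DDQ (2 equiv), 1,4-dioxane, 100 °C
Reagents that add atoms: none
Why: DDQ dehydrogenation through the only enol this ketone can form (towards C-6) gives the cross-conjugated dienone, which removes the stereocentre and makes the two enone arms enantiotopic.

Step 6
Reactants: 11 methyl (E)-4-(1-{3-[(tert-butyldiphenylsilyl)oxy]propyl}-4-oxocyclohexa-2,5-dien-1-yl)-3-methoxybut-2-enoate
Product: 12 methyl 4-(1-{3-[(tert-butyldiphenylsilyl)oxy]propyl}-4-oxocyclohexa-2,5-dien-1-yl)-3-oxobutanoate
Conditions: 1 M aq. HCl, THF, 0 °C to rt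
Reagents that add atoms: water, O
Why: Acid hydrolysis of the vinylogous carbonate (enol ether hydrolysis) unmasks the β-keto ester while the non-enolisable dienone and the silyl ether persist; the product is used at once so that no uncatalysed ring closure sets in.

Step 7
Reactants: 12 methyl 4-(1-{3-[(tert-butyldiphenylsilyl)oxy]propyl}-4-oxocyclohexa-2,5-dien-1-yl)-3-oxobutanoate
Product: 13 methyl (1S,3aS,7aS)-3a-{3-[(tert-butyldiphenylsilyl)oxy]propyl}-2,6-dioxo-2,3,3a,6,7,7a-hexahydro-1H-indene-1-carboxylate (cis-fused; 7a-H and the 3a chain on the same face; ester cis to 7a-H)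
Conditions: 1-[3,5-bis(trifluoromethyl)phenyl]-3-[(8α,9S)-6′-methoxycinchonan-9-yl]thiourea (10 mol%), toluene, −20 °C
Reagents that add atoms: none
Why: The quinuclidine nitrogen of the catalyst deprotonates the β-keto ester while the thiourea N–H bonds hold the dienone carbonyl, so the enolate carbon adds within a chiral ion pair to the β-carbon of one enone arm and the resulting ring A enolate is protonated. The closest known reaction type is the organocatalytic desymmetrising intramolecular Michael addition of tethered carbon acids to 4,4-disubstituted cyclohexadienones. Ring B closes in a 5-exo-trig mode. The quaternary carbon and the ring-fusion CH are set together by the catalyst's choice between the two enantiotopic arms, the cis fusion follows from the two-atom reach of the tether, and the ester-bearing carbon settles thermodynamically on the convex face (it is epimerisable and is removed in step 17). The step needs enantiotopic-group selectivity only: the dienone is symmetric and cannot enolise, so no regiochemical question arises, and C- over O-alkylation is secured by ring size.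

Step 8
Reactants: 13 methyl (1S,3aS,7aS)-3a-{3-[(tert-butyldiphenylsilyl)oxy]propyl}-2,6-dioxo-2,3,3a,6,7,7a-hexahydro-1H-indene-1-carboxylate
Product: 14 methyl 3a-{3-[(tert-butyldiphenylsilyl)oxy]propyl}-6-hydroxy-6-methyl-2-oxo-2,3,3a,6,7,7a-hexahydro-1H-indene-1-carboxylate (both C-6 epimers)
Conditions: MeLi (3 equiv), CeCl3 (3 equiv), THF, −78 °C; aq. NH4Cl
Reagents that add atoms: methyllithium, [Li]C
Why: The first equivalent turns the β-keto ester into its enolate, which shields ring B, and the organocerium reagent then adds 1,2 to the ring A enone (Imamoto conditions); the carbinol centre may form as a mixture because step 9 erases it.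

Step 9
Reactants: 14 methyl 3a-{3-[(tert-butyldiphenylsilyl)oxy]propyl}-6-hydroxy-6-methyl-2-oxo-2,3,3a,6,7,7a-hexahydro-1H-indene-1-carboxylate
Product: 15 methyl 3a-{3-[(tert-butyldiphenylsilyl)oxy]propyl}-6-methyl-2,4-dioxo-2,3,3a,4,7,7a-hexahydro-1H-indene-1-carboxylate
Conditions: pyridinium chlorochromate (C5H5NH)(CrO3Cl) (2.5 equiv), 4 Å MS, CH2Cl2, rt
Reagents that add atoms: pyridinium chlorochromate, [O-][Cr](=O)(=O)Cl.c1cc[nH+]cc1
Why: Babler–Dauben oxidative transposition: the chromate ester of the tertiary allylic alcohol (hexavalent chromium) undergoes a [3,3] shift that delivers a chromium-bound oxygen to C-4 and is then oxidised to the β-methyl enone, so both epimers of 14 converge on a ketone next to the quaternary carbon.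

Step 10
Reactants: 15 methyl 3a-{3-[(tert-butyldiphenylsilyl)oxy]propyl}-6-methyl-2,4-dioxo-2,3,3a,4,7,7a-hexahydro-1H-indene-1-carboxylate
Product: 16 prop-2-en-1-yl 3a-{3-[(tert-butyldiphenylsilyl)oxy]propyl}-6-methyl-2,4-dioxo-2,3,3a,4,7,7a-hexahydro-1H-indene-1-carboxylate
Conditions: allyl alcohol (10 equiv), DMAP (0.3 equiv), 4 Å MS, toluene, 110 °C
Reagents that add atoms: prop-2-en-1-ol, C=CCO
Why: β-Keto esters with an α-hydrogen transesterify through an acylketene (DMAP-catalysed, methanol taken up by the sieves); the exchange is placed here because 15 has no hydroxyl group that could intercept the acylketene.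

Step 11
Reactants: 16 prop-2-en-1-yl 3a-{3-[(tert-butyldiphenylsilyl)oxy]propyl}-6-methyl-2,4-dioxo-2,3,3a,4,7,7a-hexahydro-1H-indene-1-carboxylate
Product: 17 prop-2-en-1-yl 3a-{3-[(tert-butyldiphenylsilyl)oxy]propyl}-4-hydroxy-6-methyl-2-oxo-2,3,3a,4,7,7a-hexahydro-1H-indene-1-carboxylate (4-OH trans to the 3a chain, on the face of C-3)
Conditions: NaH (1.1 equiv), THF, 0 °C; iBu2AlH (1.5 equiv), −78 °C; aq. KNaC4H4O6
Reagents that add atoms: none
Why: The sodium enolate masks the β-keto ester, and the aluminium hydride reduces the enone carbonyl 1,2 from the side-chain face, anti to the ring B carbon that stands axial on the neighbouring quaternary centre and anti to the ring B carbon on the fusion CH, so the new hydroxyl should lie equatorial on the ring B face.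

Step 12
Reactants: 17 prop-2-en-1-yl 3a-{3-[(tert-butyldiphenylsilyl)oxy]propyl}-4-hydroxy-6-methyl-2-oxo-2,3,3a,4,7,7a-hexahydro-1H-indene-1-carboxylate
Product: 18 prop-2-en-1-yl 3a-{3-[(tert-butyldiphenylsilyl)oxy]propyl}-5,6-epoxy-4-hydroxy-6-methyl-2-oxooctahydro-1H-indene-1-carboxylate (epoxide oxygen cis to 4-OH)
Conditions: VO(acac)2 (5 mol%), tBuOOH (1.5 equiv), CH2Cl2, 0 °C to rt
Reagents that add atoms: tert-butyl hydroperoxide, CC(C)(C)OO
Why: Vanadium-catalysed hydroxyl-directed epoxidation (Sharpless–Michaelson) delivers the peroxide oxygen to the trisubstituted alkene on the face of the allylic hydroxyl, which fixes the tertiary C–O bond cis to the secondary hydroxyl.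

Step 13
Reactants: 18 prop-2-en-1-yl 3a-{3-[(tert-butyldiphenylsilyl)oxy]propyl}-5,6-epoxy-4-hydroxy-6-methyl-2-oxooctahydro-1H-indene-1-carboxylate
Product: 19 prop-2-en-1-yl 3a-{3-[(tert-butyldiphenylsilyl)oxy]propyl}-4,6-dihydroxy-6-methyl-2-oxooctahydro-1H-indene-1-carboxylate (both hydroxyls trans to the 3a chain; 6-methyl cis to it)
Conditions: LiEt3BH (4 equiv), THF, 0 °C to rt; aq. NH4Cl
Reagents that add atoms: none
Why: The hydride first deprotonates the hydroxyl and the β-keto ester (enolate protection) and then opens the trisubstituted epoxide by SN2 attack at its secondary carbon, leaving the tertiary C–O bond untouched, so the cis-1,3-diol with the methyl group on the side-chain face should result.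

Step 14
Reactants: 20 3,3-diethoxypropan-1-amine
Product: 22 prop-2-en-1-yl (3,3-diethoxypropyl)[(2-nitrophenyl)sulfonyl]carbamate, via sulfonamide 21 (not isolated)
Conditions: 2-O2NC6H4SO2Cl (1.05 equiv), Et3N (3 equiv), CH2Cl2, 0 °C; then DMAP (0.1 equiv), ClCO2CH2CH=CH2 (1.3 equiv), rt
Reagents that add atoms: 2-nitrobenzenesulfonyl chloride, O=S(=O)(Cl)c1ccccc1[N+](=O)[O-]; allyl chloroformate, C=CCOC(=O)Cl
Why: Sulfonylation of the primary amine followed in the same flask by DMAP-catalysed N-acylation of the acidic sulfonamide gives a nitrogen without N–H that will tolerate the dianion of step 16.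

Step 15
Reactants: 22 prop-2-en-1-yl (3,3-diethoxypropyl)[(2-nitrophenyl)sulfonyl]carbamate
Product: 23 prop-2-en-1-yl [(2-nitrophenyl)sulfonyl](3-oxopropyl)carbamate
Conditions: 1 M aq. HCl, acetone, rt
Reagents that add atoms: water, O
Why: Acid-catalysed acetal hydrolysis frees the aldehyde; base is avoided because the β-amino aldehyde could lose the sulfonyl carbamate by E1cB elimination.

Step 16
Reactants: 19 prop-2-en-1-yl 3a-{3-[(tert-butyldiphenylsilyl)oxy]propyl}-4,6-dihydroxy-6-methyl-2-oxooctahydro-1H-indene-1-carboxylate; 23 prop-2-en-1-yl [(2-nitrophenyl)sulfonyl](3-oxopropyl)carbamate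
Product: 24 aldol adduct: 19 carrying at C-3 a 1-hydroxy-3-{(allyloxycarbonyl)[(2-nitrophenyl)sulfonyl]amino}propyl group (mixture at C-3 and at the new carbinol)
Conditions: LiN(iPr)2 (4.5 equiv), THF, −78 to 0 °C; 23 (1.3 equiv), −78 °C; AcOH, −78 °C
Reagents that add atoms: none
Why: Weiler-type dianion aldol addition: once the two alkoxides and the ester enolate are formed, the last deprotonation takes place at the ring B methylene next to the quaternary carbon (the γ-position) and this most nucleophilic site adds to the aldehyde; the two new stereocentres are erased in step 20, and any N-to-O shift of the allyloxycarbonyl group is harmless because step 17 removes it from either atom.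

Step 17
Reactants: 24 aldol adduct
Product: 26 3a-{3-[(tert-butyldiphenylsilyl)oxy]propyl}-4,6-dihydroxy-3-{1-hydroxy-3-[(2-nitrophenyl)sulfonylamino]propyl}-6-methyloctahydro-2H-inden-2-one, via β-keto acid 25 (not isolated)
Conditions: Pd(PPh3)4 (5 mol%), morpholine (6 equiv), THF, rt
Reagents that add atoms: none
Why: Zerovalent palladium ionises both allyl groups (Tsuji–Trost deallylation with morpholine as allyl acceptor), and the β-keto acid and the N-carboxylate lose CO2 at room temperature, which spares the β-hydroxy ketone.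

Step 18
Reactants: 26 silyl ether hydroxy ketone sulfonamide
Product: 27 4,6-dihydroxy-3-{1-hydroxy-3-[(2-nitrophenyl)sulfonylamino]propyl}-3a-(3-hydroxypropyl)-6-methyloctahydro-2H-inden-2-one
Conditions: HF·pyridine, pyridine, THF, 0 °C to rt
Reagents that add atoms: none
Why: Buffered fluoride cleaves the silyl ether through Si–F bond formation without the basicity that would trigger retro-aldol or elimination of the β-hydroxy ketone.

Step 19
Reactants: 27 primary alcohol sulfonamide
Product: 28 N-(2-nitrophenylsulfonyl) azonane triol (ring C closed between nitrogen and the terminal carbon of the 3a chain)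
Conditions: PPh3 (3 equiv), DIAD (3 equiv), toluene/THF, 0.003 M, rt
Reagents that add atoms: none
Why: Fukuyama–Mitsunobu N-alkylation: only the 2-nitrobenzenesulfonamide N–H is acidic enough to act as pronucleophile and only the primary hydroxyl is activated readily, so high dilution should give the nine-membered ring C without touching a stereocentre.

Step 20
Reactants: 28 N-(2-nitrophenylsulfonyl) azonane triol
Product: 30 N-(2-nitrophenylsulfonyl) derivative of the target (E-enone diacetate), via triacetate 29 (not isolated)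
Conditions: Ac2O (10 equiv), DMAP (1 equiv), Et3N, CH2Cl2, 35 °C; then DBU (3 equiv), 0 °C to rt
Reagents that add atoms: acetic anhydride, CC(=O)OC(C)=O
Why: DMAP-catalysed (Steglich-type) acetylation esterifies the secondary, the tertiary and the aldol hydroxyl, and DBU then eliminates the β-acetoxy ketone by E1cB to the conjugated enone, whose E geometry is fixed because a nine-membered ring can only hold the cis ring alkene.

Step 21
Reactants: 30 N-(2-nitrophenylsulfonyl) enone diacetate
Product: 31 CNP0120442.1
Conditions: PhSH (2 equiv), K2CO3 (3 equiv), MeCN, rt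
Reagents that add atoms: none
Why: Fukuyama deprotection: thiolate adds to the nitroarene (Meisenheimer complex, ipso substitution) and the sulfonamide collapses with loss of SO2 to the secondary amine; the acetates are stable to anhydrous carbonate and any thiol adduct of the enone is expected to revert.

Compound list
1 | pentane-1,5-diol | OCCCCCO | starting material
2 | 5-[(tert-butyldiphenylsilyl)oxy]pentan-1-ol | OCCCCCO[Si](c1ccccc1)(c1ccccc1)C(C)(C)C | intermediate
3 | 5-[(tert-butyldiphenylsilyl)oxy]pentanal | O=CCCCCO[Si](c1ccccc1)(c1ccccc1)C(C)(C)C | intermediate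
4 | methyl (E)-4-bromo-3-methoxybut-2-enoate | COC(=O)/C=C(\CBr)OC | starting material
5 | N-cyclohexyl aldimine of 3 (not isolated) | C1CCCCC1N=CCCCCO[Si](c1ccccc1)(c1ccccc1)C(C)(C)C | intermediate
6 | methyl (E)-8-[(tert-butyldiphenylsilyl)oxy]-5-[(cyclohexylimino)methyl]-3-methoxyoct-2-enoate (not isolated, racemic) | COC(=O)/C=C(\CC(C=NC1CCCCC1)CCCO[Si](c1ccccc1)(c1ccccc1)C(C)(C)C)OC | intermediate
7 | methyl (E)-8-[(tert-butyldiphenylsilyl)oxy]-5-formyl-3-methoxyoct-2-enoate (racemic) | COC(=O)/C=C(\CC(C=O)CCCO[Si](c1ccccc1)(c1ccccc1)C(C)(C)C)OC | intermediate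
8 | methyl vinyl ketone (but-3-en-2-one) | CC(=O)C=C | starting material
9 | methyl (E)-5-{3-[(tert-butyldiphenylsilyl)oxy]propyl}-5-formyl-3-methoxy-8-oxonon-2-enoate (not isolated, racemic) | COC(=O)/C=C(\CC(C=O)(CCC(C)=O)CCCO[Si](c1ccccc1)(c1ccccc1)C(C)(C)C)OC | intermediate
10 | methyl (E)-4-(1-{3-[(tert-butyldiphenylsilyl)oxy]propyl}-4-oxocyclohex-2-en-1-yl)-3-methoxybut-2-enoate (racemic) | O=C1C=CC(CCCO[Si](c2ccccc2)(c2ccccc2)C(C)(C)C)(C/C(OC)=C\C(=O)OC)CC1 | intermediate
11 | methyl (E)-4-(1-{3-[(tert-butyldiphenylsilyl)oxy]propyl}-4-oxocyclohexa-2,5-dien-1-yl)-3-methoxybut-2-enoate | O=C1C=CC(CCCO[Si](c2ccccc2)(c2ccccc2)C(C)(C)C)(C/C(OC)=C\C(=O)OC)C=C1 | intermediate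
12 | methyl 4-(1-{3-[(tert-butyldiphenylsilyl)oxy]propyl}-4-oxocyclohexa-2,5-dien-1-yl)-3-oxobutanoate (key-step precursor, achiral) | O=C1C=CC(CCCO[Si](c2ccccc2)(c2ccccc2)C(C)(C)C)(CC(=O)CC(=O)OC)C=C1 | intermediate
13 | methyl (1S,3aS,7aS)-3a-{3-[(tert-butyldiphenylsilyl)oxy]propyl}-2,6-dioxo-2,3,3a,6,7,7a-hexahydro-1H-indene-1-carboxylate (key-step product, cis-fused) | C1=CC(=O)C[C@H]2[C@H](C(=O)OC)C(=O)C[C@]21CCCO[Si](c1ccccc1)(c1ccccc1)C(C)(C)C | intermediate
14 | methyl 3a-{3-[(tert-butyldiphenylsilyl)oxy]propyl}-6-hydroxy-6-methyl-2-oxo-2,3,3a,6,7,7a-hexahydro-1H-indene-1-carboxylate (both C-6 epimers; other centres as in 13) | C1=CC(C)(O)C[C@H]2[C@H](C(=O)OC)C(=O)C[C@]21CCCO[Si](c1ccccc1)(c1ccccc1)C(C)(C)C | intermediate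
15 | methyl 3a-{3-[(tert-butyldiphenylsilyl)oxy]propyl}-6-methyl-2,4-dioxo-2,3,3a,4,7,7a-hexahydro-1H-indene-1-carboxylate (cis-fused as in 13) | O=C1C=C(C)C[C@H]2[C@H](C(=O)OC)C(=O)C[C@]21CCCO[Si](c1ccccc1)(c1ccccc1)C(C)(C)C | intermediate
16 | prop-2-en-1-yl ester analogue of 15 | O=C1C=C(C)C[C@H]2[C@H](C(=O)OCC=C)C(=O)C[C@]21CCCO[Si](c1ccccc1)(c1ccccc1)C(C)(C)C | intermediate
17 | prop-2-en-1-yl 3a-{3-[(tert-butyldiphenylsilyl)oxy]propyl}-4-hydroxy-6-methyl-2-oxo-2,3,3a,4,7,7a-hexahydro-1H-indene-1-carboxylate (4-OH trans to the 3a chain) | O[C@H]1C=C(C)C[C@H]2[C@H](C(=O)OCC=C)C(=O)C[C@]21CCCO[Si](c1ccccc1)(c1ccccc1)C(C)(C)C | intermediate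
18 | prop-2-en-1-yl 3a-{3-[(tert-butyldiphenylsilyl)oxy]propyl}-5,6-epoxy-4-hydroxy-6-methyl-2-oxooctahydro-1H-indene-1-carboxylate (epoxide cis to 4-OH) | O[C@H]1[C@H]3O[C@@]3(C)C[C@H]2[C@H](C(=O)OCC=C)C(=O)C[C@]21CCCO[Si](c1ccccc1)(c1ccccc1)C(C)(C)C | intermediate
19 | prop-2-en-1-yl 3a-{3-[(tert-butyldiphenylsilyl)oxy]propyl}-4,6-dihydroxy-6-methyl-2-oxooctahydro-1H-indene-1-carboxylate (4-OH and 6-OH cis to each other and trans to the 3a chain; 6-methyl cis to the chain) | O[C@H]1C[C@@](C)(O)C[C@H]2[C@H](C(=O)OCC=C)C(=O)C[C@]21CCCO[Si](c1ccccc1)(c1ccccc1)C(C)(C)C | intermediate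
20 | 3,3-diethoxypropan-1-amine | CCOC(CCN)OCC | starting material
21 | N-(3,3-diethoxypropyl)-2-nitrobenzenesulfonamide (not isolated) | CCOC(CCNS(=O)(=O)c1ccccc1[N+](=O)[O-])OCC | intermediate
22 | prop-2-en-1-yl (3,3-diethoxypropyl)[(2-nitrophenyl)sulfonyl]carbamate | CCOC(CCN(C(=O)OCC=C)S(=O)(=O)c1ccccc1[N+](=O)[O-])OCC | intermediate
23 | prop-2-en-1-yl [(2-nitrophenyl)sulfonyl](3-oxopropyl)carbamate | O=CCCN(C(=O)OCC=C)S(=O)(=O)c1ccccc1[N+](=O)[O-] | intermediate
24 | aldol adduct: 19 with a 1-hydroxy-3-{(allyloxycarbonyl)[(2-nitrophenyl)sulfonyl]amino}propyl group at C-3 (mixture at C-3 and the new carbinol) | O[C@H]1C[C@@](C)(O)C[C@H]2[C@H](C(=O)OCC=C)C(=O)C(C(O)CCN(C(=O)OCC=C)S(=O)(=O)c3ccccc3[N+](=O)[O-])[C@]21CCCO[Si](c1ccccc1)(c1ccccc1)C(C)(C)C | intermediate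
25 | β-keto acid from 24 after loss of both allyl groups (not isolated) | O[C@H]1C[C@@](C)(O)C[C@H]2[C@H](C(=O)O)C(=O)C(C(O)CCNS(=O)(=O)c3ccccc3[N+](=O)[O-])[C@]21CCCO[Si](c1ccccc1)(c1ccccc1)C(C)(C)C | intermediate
26 | 3a-{3-[(tert-butyldiphenylsilyl)oxy]propyl}-4,6-dihydroxy-3-{1-hydroxy-3-[(2-nitrophenyl)sulfonylamino]propyl}-6-methyloctahydro-2H-inden-2-one (ring A as in 19) | O[C@H]1C[C@@](C)(O)C[C@H]2CC(=O)C(C(O)CCNS(=O)(=O)c3ccccc3[N+](=O)[O-])[C@]21CCCO[Si](c1ccccc1)(c1ccccc1)C(C)(C)C | intermediate
27 | 4,6-dihydroxy-3-{1-hydroxy-3-[(2-nitrophenyl)sulfonylamino]propyl}-3a-(3-hydroxypropyl)-6-methyloctahydro-2H-inden-2-one | O[C@H]1C[C@@](C)(O)C[C@H]2CC(=O)C(C(O)CCNS(=O)(=O)c3ccccc3[N+](=O)[O-])[C@]21CCCO | intermediate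
28 | N-(2-nitrophenylsulfonyl) azonane triol (rings A, B and C in place; hydroxyl on the ring C carbon next to the ring B α-carbon, as a mixture) | O[C@H]1C[C@@](C)(O)C[C@H]2CC(=O)C3C(O)CCN(S(=O)(=O)c4ccccc4[N+](=O)[O-])CCC[C@@]321 | intermediate
29 | triacetate of 28 (not isolated) | CC(=O)O[C@H]1C[C@@](C)(OC(C)=O)C[C@H]2CC(=O)C3C(OC(C)=O)CCN(S(=O)(=O)c4ccccc4[N+](=O)[O-])CCC[C@@]321 | intermediate
30 | N-(2-nitrophenylsulfonyl) derivative of the target (E-enone; both acetates) | CC(=O)O[C@H]1C[C@@](C)(OC(C)=O)C[C@H]2CC(=O)/C3=C/CCN(S(=O)(=O)c4ccccc4[N+](=O)[O-])CCC[C@@]321 | intermediate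
31 | CNP0120442.1: tricyclic amino enone diacetate (secondary acetoxy carbon S; tertiary acetoxy carbon S; ring-fusion CH S; quaternary carbon S; E-enone) | CC(=O)O[C@H]1C[C@@](C)(OC(C)=O)C[C@H]2CC(=O)/C3=C/CCNCCC[C@@]321 | target

Total step count: 21 (19 in the main line, 2 for aldehyde 23).
Longest linear sequence: 19 steps (steps 1 to 13 and 16 to 21).

Steps most likely to fail

Step 7. The catalyst may discriminate poorly between the two enone arms, or an uncatalysed ring closure may run alongside and dilute the enantiomeric excess. The fallback replaces the catalyst by a stoichiometric chiral auxiliary and sets out from 12. Condensation with 1-phenylethylamine (cat. AcOH, 4 Å MS, toluene), using the enantiomer that leads to 13, would give the Z-enamino ester F1. On warming (MgBr2·OEt2 if needed) the chiral secondary enamine should add to one enone arm in an aza-ene-type Michael addition to give the bicyclic enamino ester F2. Hydrolysis with aqueous AcOH releases the amine and comes back to the route at 13; the induced sense is to be established on the first run.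

Step 16. The functionalised aldehyde may be enolised with loss of the sulfonyl carbamate, may transfer its acyl group, or may take up an electron at the nitroarene before the carbanion adds. The fallback introduces nitrogen after the aldol and sets out from 19. The same polyanion is added to commercial 3-[(tert-butyldimethylsilyl)oxy]propanal to give the aldol F3. Pd(PPh3)4 and morpholine remove the allyl ester to the β-keto acid F4, which loses CO2 to the ketone F5. PPTS in MeOH cleaves the primary tert-butyldimethylsilyl ether selectively to the alcohol F6. A Mitsunobu reaction of F6 with 2-nitrobenzenesulfonamide (PPh3, DIAD) at the primary hydroxyl comes back to the route at 26.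

Step 19. Intermolecular N-alkylation to oligomers may outrun closure of the nine-membered ring, or the betaine may dehydrate the β-hydroxy ketone. The fallback separates activation from closure and sets out from 27. I2, PPh3 and imidazole convert the primary alcohol selectively into the iodide F7. Slow addition of F7 to Cs2CO3 in MeCN (0.002 M, 50 °C) closes ring C by sulfonamide alkylation and comes back to the route at 28.

Further compounds
F1 | step 7 | methyl (Z)-4-(1-{3-[(tert-butyldiphenylsilyl)oxy]propyl}-4-oxocyclohexa-2,5-dien-1-yl)-3-[(1-phenylethyl)amino]but-2-enoate (one enantiomer; the SMILES of F1 and F2 omit the configuration of the auxiliary) | O=C1C=CC(CCCO[Si](c2ccccc2)(c2ccccc2)C(C)(C)C)(C/C(NC(C)c2ccccc2)=C/C(=O)OC)C=C1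
F2 | step 7 | methyl 3a-{3-[(tert-butyldiphenylsilyl)oxy]propyl}-6-oxo-2-[(1-phenylethyl)amino]-3,3a,7,7a-tetrahydro-6H-indene-1-carboxylate (cis-fused as in 13) | C1=CC(=O)C[C@H]2C(C(=O)OC)=C(NC(C)c3ccccc3)C[C@]21CCCO[Si](c1ccccc1)(c1ccccc1)C(C)(C)C
F3 | step 16 | aldol adduct of 19 with 3-[(tert-butyldimethylsilyl)oxy]propanal (C-3 carries a 3-[(tert-butyldimethylsilyl)oxy]-1-hydroxypropyl group) | O[C@H]1C[C@@](C)(O)C[C@H]2[C@H](C(=O)OCC=C)C(=O)C(C(O)CCO[Si](C)(C)C(C)(C)C)[C@]21CCCO[Si](c1ccccc1)(c1ccccc1)C(C)(C)C
F4 | step 16 | β-keto acid from F3 | O[C@H]1C[C@@](C)(O)C[C@H]2[C@H](C(=O)O)C(=O)C(C(O)CCO[Si](C)(C)C(C)(C)C)[C@]21CCCO[Si](c1ccccc1)(c1ccccc1)C(C)(C)C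
F5 | step 16 | decarboxylated ketone from F4 | O[C@H]1C[C@@](C)(O)C[C@H]2CC(=O)C(C(O)CCO[Si](C)(C)C(C)(C)C)[C@]21CCCO[Si](c1ccccc1)(c1ccccc1)C(C)(C)C
F6 | step 16 | 3a-{3-[(tert-butyldiphenylsilyl)oxy]propyl}-3-(1,3-dihydroxypropyl)-4,6-dihydroxy-6-methyloctahydro-2H-inden-2-one | O[C@H]1C[C@@](C)(O)C[C@H]2CC(=O)C(C(O)CCO)[C@]21CCCO[Si](c1ccccc1)(c1ccccc1)C(C)(C)C
F7 | step 19 | 4,6-dihydroxy-3-{1-hydroxy-3-[(2-nitrophenyl)sulfonylamino]propyl}-3a-(3-iodopropyl)-6-methyloctahydro-2H-inden-2-one | O[C@H]1C[C@@](C)(O)C[C@H]2CC(=O)C(C(O)CCNS(=O)(=O)c3ccccc3[N+](=O)[O-])[C@]21CCCI
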